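**Retrosynthetic overview**
1. Target ⇒ diacetylation, desilylation and CBS reduction of a ten-membered 2-oxo-germacradienolide, which comes from the ring-contracted allylic boronate 21.
2. 21 ⇒ ring contraction: in seco-compound 17 a diazoalkane at C-2 adds to the alkenylboronic acid at C-1 to give an eleven-membered cyclic boronate; a 1,2-shift of C-1 from boron to C-2 makes the C1–C2 bond and closes the ten-membered ring (second ring).
3. 17 ⇒ cross-metathesis with vinyl boronate (C-1) and asymmetric methallylboration of the 4-formylbutenolide 12 (C8–C9, C-8).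
4. 12 ⇒ butenolide (first ring) by alkoxide-directed anti-carbomagnesiation and CO2 trapping of propargylic alcohol 8 (C7–C8, C11–C12).
5. 8 ⇒ zinc–ProPhenol alkynylation (C-6) of enal 5 (from 4,4-dimethoxybut-1-yne by methylalumination) with silyl propargyl ether 7.

Convention: positions use germacrane numbering (ring C-1 to C-10; lactone O on C-6; C-11, C-12, C-13 = lactone α-carbon, carbonyl, CH2O; C-14 on C-10; C-15 on C-4). The target is (2R,6R,8S,1(10)E,4E).

**Route**

Step 1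
Reactants: 1 4,4-dimethoxybut-1-yne
Product: 3 (E)-1-iodo-4,4-dimethoxy-2-methylbut-1-ene, via alkenylalane 2 (not isolated)
Conditions: AlMe3 (2.5 equiv), Cp2ZrCl2 (0.2 equiv), H2O (1 equiv), CH2Cl2, −23 °C; then I2, THF, −23 → 0 °C
Reagents that add atoms: trimethylaluminium C[Al](C)C; iodine II
Why: Negishi zirconium-catalysed methylalumination adds Me and Al syn across the terminal alkyne with Al at the terminus, and iodinolysis with retention gives the (E)-iodide that fixes the C4=C5 geometry; the cold water-accelerated variant spares the acetal.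

Step 2
Reactants: 3 (E)-1-iodo-4,4-dimethoxy-2-methylbut-1-ene
Product: 5 (E)-5,5-dimethoxy-3-methylpent-2-enal, via alkenyllithium 4 (not isolated)
Conditions: t-BuLi (2.1 equiv), Et2O, −78 °C; then DMF, −78 → 0 °C; H2O
Reagents that add atoms: N,N-dimethylformamide CN(C)C=O
Why: lithium–iodine exchange with retention of alkene geometry followed by Bouveault-type formylation gives the (E)-enal (C-6 aldehyde).

Step 3
Reactants: 6 prop-2-yn-1-ol
Product: 7 tert-butyl(diphenyl)(prop-2-ynyloxy)silane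
Conditions: TBDPSCl, imidazole, CH2Cl2, 0 → 23 °C
Reagents that add atoms: tert-butyl(chloro)diphenylsilane CC(C)(C)[Si](Cl)(c1ccccc1)c1ccccc1
Why: standard silyl ether formation; this bulky ether on the future C-13 oxygen survives Grignard reagents, peroxide and dilute acid later.

Step 4
Reactants: 5 (E)-5,5-dimethoxy-3-methylpent-2-enal; 7 tert-butyl(diphenyl)(prop-2-ynyloxy)silane
Product: 8 (4R,5E)-1-[tert-butyl(diphenyl)silyl]oxy-8,8-dimethoxy-6-methyloct-5-en-2-yn-4-ol
Conditions: Me2Zn (3 equiv), (S,S)-ProPhenol (20 mol%), Ph3PO (40 mol%), toluene, 0 → 4 °C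
Reagents that add atoms: none
Why: Trost zinc–ProPhenol alkynylation of an α,β-unsaturated aldehyde; the dinuclear zinc catalyst delivers the alkynylzinc to one face of the enal and sets C-6 as (R), the antipodal ligand giving the enantiomer.

Step 5
Reactants: 8 (4R,5E)-1-[tert-butyl(diphenyl)silyl]oxy-8,8-dimethoxy-6-methyloct-5-en-2-yn-4-ol
Product: 10 (5R)-3-{[tert-butyl(diphenyl)silyl]oxymethyl}-5-[(E)-4,4-dimethoxy-2-methylbut-1-enyl]-4-{[isopropoxy(dimethyl)silyl]methyl}furan-2(5H)-one, via alkenylmagnesium chelate 9 (not isolated)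
Conditions: (i-PrO)Me2SiCH2MgCl (4 equiv), CuI (copper iodide, 10 mol%), THF, 0 → 23 °C; then CO2 (1 atm), −20 → 23 °C; aq. citric acid
Reagents that add atoms: [isopropoxy(dimethyl)silyl]methylmagnesium chloride CC(C)O[Si](C)(C)C[Mg]Cl; carbon dioxide O=C=O
Why: Duboudin–Fallis alkoxide-directed anti-carbomagnesiation puts the silylmethyl group (future C-8) on the alkyne carbon next to the carbinol and magnesium on the distal carbon cis to oxygen, so carboxylation and acidification close the butenolide directly with C-6 untouched.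

Step 6
Reactants: 10 the silylmethyl butenolide
Product: 11 (5R)-3-{[tert-butyl(diphenyl)silyl]oxymethyl}-5-[(E)-4,4-dimethoxy-2-methylbut-1-enyl]-4-(hydroxymethyl)furan-2(5H)-one
Conditions: H2O2 (30% aq.), KF, KHCO3, THF/MeOH, 23 °C
Reagents that add atoms: hydrogen peroxide OO
Why: Tamao–Fleming oxidation turns the alkoxysilane C–Si bond into C–OH under bicarbonate-buffered peroxide that leaves the lactone, acetal and TBDPS ether alone.

Step 7
Reactants: 11 the hydroxymethyl butenolide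
Product: 12 (2R)-4-{[tert-butyl(diphenyl)silyl]oxymethyl}-2-[(E)-4,4-dimethoxy-2-methylbut-1-enyl]-5-oxo-2,5-dihydrofuran-3-carbaldehyde
Conditions: Dess–Martin periodinane, CH2Cl2, 0 → 23 °C
Reagents that add atoms: none
Why: Dess–Martin oxidation of the primary allylic alcohol works without base, which avoids epimerisation of the γ-stereocentre C-6.

Step 8
Reactants: 12 the 4-formylbutenolide
Product: 13 (5R)-3-{[tert-butyl(diphenyl)silyl]oxymethyl}-5-[(E)-4,4-dimethoxy-2-methylbut-1-enyl]-4-[(1S)-1-hydroxy-3-methylbut-3-enyl]furan-2(5H)-one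
Conditions: (S)-TRIP [(S)-3,3′-bis(2,4,6-triisopropylphenyl)-1,1′-binaphthyl-2,2′-diyl hydrogen phosphate] (5 mol%), 2-methylallylboronic acid pinacol ester (1.5 equiv), toluene, −30 °C
Reagents that add atoms: 4,4,5,5-tetramethyl-2-(2-methylprop-2-enyl)-1,3,2-dioxaborolane CC(=C)CB1OC(C)(C)C(C)(C)O1
Why: chiral phosphoric acid-catalysed allylboration (Antilla) through a closed six-membered transition state; the (S)-acid directs the methallyl group to the Si face of the aldehyde and sets C-8 as (S) under neutral conditions.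

Step 9
Reactants: 13 the methallyl carbinol
Product: 14 (5R)-3-{[tert-butyl(diphenyl)silyl]oxymethyl}-5-[(E)-4,4-dimethoxy-2-methylbut-1-enyl]-4-[(1S,3E)-1-hydroxy-3-methyl-4-(4,4,5,5-tetramethyl-1,3,2-dioxaborolan-2-yl)but-3-enyl]furan-2(5H)-one
Conditions: second-generation Grubbs catalyst (10 mol%), vinylboronic acid pinacol ester (5 equiv), CH2Cl2, 40 °C
Reagents that add atoms: 4,4,5,5-tetramethyl-2-vinyl-1,3,2-dioxaborolane C=CB1OC(C)(C)C(C)(C)O1
Why: ruthenium-catalysed cross-metathesis of a 1,1-disubstituted alkene with vinyl pinacol boronate (Grubbs) gives the trisubstituted alkenyl boronate with boron trans to the larger chain (E at C1=C10); the tri- and tetrasubstituted alkenes elsewhere are inert.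

Step 10
Reactants: 14 the alkenyl pinacol boronate acetal
Product: 17 the seco-compound: N-[2-(trifluoromethyl)phenylsulfonyl]hydrazone of the C-2 aldehyde carrying the free (E)-alkenylboronic acid at C-1 (6R,8S; 8-OH free; 13-OTBDPS), via aldehyde 15 (not isolated), via hydrazone pinacol boronate 16 (not isolated)
Conditions: 2-(CF3)C6H4SO2NHNH2 (1.1 equiv), 0.1 M HCl (aq.)/THF, 23 °C; then MeB(OH)2 (10 equiv), 23 °C; evaporation
Reagents that add atoms: 2-(trifluoromethyl)benzenesulfonohydrazide NNS(=O)(=O)c1ccccc1C(F)(F)F; water O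
Why: acid-catalysed acetal cleavage in the presence of the sulfonyl hydrazide traps the β,γ-unsaturated aldehyde at once as its hydrazone, and transesterification with excess volatile methylboronic acid frees the boronic acid; no stereocentre is touched.

Step 11
Reactants: 17 the seco boronic acid hydrazone
Product: 21 (6R,8S,1(10)E,4E)-13-[tert-butyl(diphenyl)silyl]oxy-8-hydroxy-2-(4,4,5,5-tetramethyl-1,3,2-dioxaborolan-2-yl)germacra-1(10),4,7(11)-trien-12,6-olide (C-2 epimers), via diazoalkane 18 (not isolated), via cyclic boronate zwitterion 19 (not isolated), via allylboronic acid 20 (not isolated)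
Conditions: NaH (1.0 equiv), THF (1 mM), −40 → 25 °C, 8 h; then pinacol (3 equiv), MgSO4, 25 °C
Reagents that add atoms: pinacol CC(C)(O)C(C)(C)O
Why: Proposed new method: ring contraction by an intramolecular 1,2-boronate shift: the sodium salt of the sulfonylhydrazone releases the non-stabilised diazoalkane below 25 °C, its nucleophilic carbon adds to the empty p-orbital of the tethered alkenylboronic acid to give the eleven-membered zwitterion 19, and anti-periplanar 1,2-migration of the alkenyl carbon C-1 from boron to C-2 with loss of N2 expels boron from the ring and leaves the ten-membered carbocycle with the alkene geometry retained; the closest known reactions are the intermolecular Barluenga reductive coupling of sulfonylhydrazones with boronic acids and the room-temperature diazoalkane–boronic acid couplings that keep the boron (Ley), new here being the intramolecular medium-ring version at high dilution; C-2 forms as an epimer mixture that converges in steps 14 and 15.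

Step 12
Reactants: 21 the macrocyclic allylic boronate
Product: 22 the C-8 methacrylate: (6R,8S)-13-[tert-butyl(diphenyl)silyl]oxy-8-(2-methylprop-2-enoyloxy)-2-(4,4,5,5-tetramethyl-1,3,2-dioxaborolan-2-yl)germacra-1(10),4,7(11)-trien-12,6-olide (C-2 epimers)
Conditions: methacrylic anhydride (2 equiv), Et3N, DMAP (10 mol%), CH2Cl2, 0 → 23 °C
Reagents that add atoms: methacrylic anhydride CC(=C)C(=O)OC(=O)C(C)=C
Why: DMAP-catalysed acylation of the only free hydroxyl; the allylic pinacol boronate masks the C-2 oxygen and is inert to these conditions.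

Step 13
Reactants: 22 the methacrylate boronate
Product: 23 (6R,8S)-13-[tert-butyl(diphenyl)silyl]oxy-2-hydroxy-8-(2-methylprop-2-enoyloxy)germacra-1(10),4,7(11)-trien-12,6-olide (C-2 epimers)
Conditions: NaBO3·4H2O (5 equiv), THF/H2O, 23 °C
Reagents that add atoms: sodium perborate [Na+].[O-]OB=O
Why: perborate oxidation of the allylic C–B bond proceeds by 1,2-migration to oxygen with retention and without allylic transposition, under conditions mild enough for the esters.

Step 14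
Reactants: 23 the C-2 epimeric allylic alcohols
Product: 24 (6R,8S)-13-[tert-butyl(diphenyl)silyl]oxy-8-(2-methylprop-2-enoyloxy)-2-oxogermacra-1(10),4,7(11)-trien-12,6-olide
Conditions: MnO2 (activated, 20 equiv), CH2Cl2, 23 °C
Reagents that add atoms: none
Why: MnO2 oxidation of the allylic alcohol removes the uncontrolled C-2 centre and gives a single enone without base, so the β,γ-alkene does not move into conjugation.

Step 15
Reactants: 24 the enone
Product: 25 (2R,6R,8S)-13-[tert-butyl(diphenyl)silyl]oxy-2-hydroxy-8-(2-methylprop-2-enoyloxy)germacra-1(10),4,7(11)-trien-12,6-olide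
Conditions: (S)-Me-CBS oxazaborolidine (0.5 equiv), catecholborane (1.8 equiv), toluene/CH2Cl2, −78 °C; then MeOH
Reagents that add atoms: none
Why: Corey–Bakshi–Shibata reduction; the alkenyl group acts as the large substituent, so the (S)-catalyst delivers hydride under reagent control to give the (2R)-alcohol at −78 °C, where the esters and the lactone are not reduced.

Step 16
Reactants: 25 the (2R)-alcohol
Product: 26 (2R,6R,8S)-2,13-dihydroxy-8-(2-methylprop-2-enoyloxy)germacra-1(10),4,7(11)-trien-12,6-olide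
Conditions: HF·pyridine, pyridine, THF, 0 → 23 °C
Reagents that add atoms: none
Why: buffered fluoride desilylation removes the TBDPS group without acid, which the 1,5-diene and the allylic alcohol would not tolerate.

Step 17
Reactants: 26 the diol
Product: 27 (2R,6R,8S,1(10)E,4E)-2,13-diacetoxy-8-(2-methylprop-2-enoyloxy)germacra-1(10),4,7(11)-trien-12,6-olide (CNP0309304.1)
Conditions: Ac2O (4 equiv), pyridine, DMAP (5 mol%), CH2Cl2, 0 °C
Reagents that add atoms: acetic anhydride CC(=O)OC(C)=O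
Why: DMAP-catalysed acetylation of the secondary allylic C-2 hydroxyl and the primary C-13 hydroxyl in one operation completes the target with no stereocentre affected.

**Compound list**

1 | 4,4-dimethoxybut-1-yne | C#CCC(OC)OC | starting material
2 | [(E)-4,4-dimethoxy-2-methylbut-1-enyl]dimethylalane | COC(OC)C/C(C)=C/[Al](C)C | intermediate (not isolated)
3 | (E)-1-iodo-4,4-dimethoxy-2-methylbut-1-ene | COC(OC)C/C(C)=C/I | intermediate
4 | [(E)-4,4-dimethoxy-2-methylbut-1-enyl]lithium | COC(OC)C/C(C)=C/[Li] | intermediate (not isolated)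
5 | (E)-5,5-dimethoxy-3-methylpent-2-enal | COC(OC)C/C(C)=C/C=O | intermediate
6 | prop-2-yn-1-ol | C#CCO | starting material
7 | tert-butyl(diphenyl)(prop-2-ynyloxy)silane | C#CCO[Si](c1ccccc1)(c1ccccc1)C(C)(C)C | intermediate
8 | (4R,5E)-1-[tert-butyl(diphenyl)silyl]oxy-8,8-dimethoxy-6-methyloct-5-en-2-yn-4-ol | COC(OC)C/C(C)=C/[C@@H](O)C#CCO[Si](c1ccccc1)(c1ccccc1)C(C)(C)C | intermediate
9 | (5R)-3-{[tert-butyl(diphenyl)silyl]oxymethyl}-5-[(E)-4,4-dimethoxy-2-methylbut-1-enyl]-4-{[isopropoxy(dimethyl)silyl]methyl}-2,5-dihydro-1,2-oxamagnesole | COC(OC)C/C(C)=C/[C@H]1O[Mg]C(CO[Si](c2ccccc2)(c2ccccc2)C(C)(C)C)=C1C[Si](C)(C)OC(C)C | intermediate (not isolated)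
10 | (5R)-3-{[tert-butyl(diphenyl)silyl]oxymethyl}-5-[(E)-4,4-dimethoxy-2-methylbut-1-enyl]-4-{[isopropoxy(dimethyl)silyl]methyl}furan-2(5H)-one | COC(OC)C/C(C)=C/[C@H]1OC(=O)C(CO[Si](c2ccccc2)(c2ccccc2)C(C)(C)C)=C1C[Si](C)(C)OC(C)C | intermediate
11 | (5R)-3-{[tert-butyl(diphenyl)silyl]oxymethyl}-5-[(E)-4,4-dimethoxy-2-methylbut-1-enyl]-4-(hydroxymethyl)furan-2(5H)-one | COC(OC)C/C(C)=C/[C@H]1OC(=O)C(CO[Si](c2ccccc2)(c2ccccc2)C(C)(C)C)=C1CO | intermediate
12 | (2R)-4-{[tert-butyl(diphenyl)silyl]oxymethyl}-2-[(E)-4,4-dimethoxy-2-methylbut-1-enyl]-5-oxo-2,5-dihydrofuran-3-carbaldehyde | COC(OC)C/C(C)=C/[C@H]1OC(=O)C(CO[Si](c2ccccc2)(c2ccccc2)C(C)(C)C)=C1C=O | intermediate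
13 | (5R)-3-{[tert-butyl(diphenyl)silyl]oxymethyl}-5-[(E)-4,4-dimethoxy-2-methylbut-1-enyl]-4-[(1S)-1-hydroxy-3-methylbut-3-enyl]furan-2(5H)-one | COC(OC)C/C(C)=C/[C@H]1OC(=O)C(CO[Si](c2ccccc2)(c2ccccc2)C(C)(C)C)=C1[C@@H](O)CC(C)=C | intermediate
14 | (5R)-3-{[tert-butyl(diphenyl)silyl]oxymethyl}-5-[(E)-4,4-dimethoxy-2-methylbut-1-enyl]-4-[(1S,3E)-1-hydroxy-3-methyl-4-(4,4,5,5-tetramethyl-1,3,2-dioxaborolan-2-yl)but-3-enyl]furan-2(5H)-one | COC(OC)C/C(C)=C/[C@H]1OC(=O)C(CO[Si](c2ccccc2)(c2ccccc2)C(C)(C)C)=C1[C@@H](O)C/C(C)=C/B1OC(C)(C)C(C)(C)O1 | intermediate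
15 | C-2 aldehyde of 14 (acetal cleaved; pinacol boronate kept) | O=CC/C(C)=C/[C@H]1OC(=O)C(CO[Si](c2ccccc2)(c2ccccc2)C(C)(C)C)=C1[C@@H](O)C/C(C)=C/B1OC(C)(C)C(C)(C)O1 | intermediate (not isolated)
16 | N-[2-(trifluoromethyl)phenylsulfonyl]hydrazone of 15 (pinacol boronate kept) | FC(F)(F)c1ccccc1S(=O)(=O)NN=CC/C(C)=C/[C@H]1OC(=O)C(CO[Si](c2ccccc2)(c2ccccc2)C(C)(C)C)=C1[C@@H](O)C/C(C)=C/B1OC(C)(C)C(C)(C)O1 | intermediate (not isolated)
17 | seco-compound: N-[2-(trifluoromethyl)phenylsulfonyl]hydrazone at C-2 with free (E)-alkenylboronic acid at C-1 (6R,8S) | FC(F)(F)c1ccccc1S(=O)(=O)NN=CC/C(C)=C/[C@H]1OC(=O)C(CO[Si](c2ccccc2)(c2ccccc2)C(C)(C)C)=C1[C@@H](O)C/C(C)=C/B(O)O | intermediate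
18 | C-2 diazoalkane of the seco boronic acid | [N-]=[N+]=CC/C(C)=C/[C@H]1OC(=O)C(CO[Si](c2ccccc2)(c2ccccc2)C(C)(C)C)=C1[C@@H](O)C/C(C)=C/B(O)O | intermediate (not isolated)
19 | eleven-membered cyclic boronate zwitterion (B bonded to C-1 and C-2; diazonium on C-2) | O[C@H]1C/C(C)=C/[B-](O)(O)C([N+]#N)C/C(C)=C/[C@H]2OC(=O)C(CO[Si](c3ccccc3)(c3ccccc3)C(C)(C)C)=C12 | intermediate (not isolated)
20 | ring-contracted allylboronic acid: (6R,8S)-13-silyloxy-8-hydroxy-2-(dihydroxyboryl)germacra-1(10),4,7(11)-trien-12,6-olide (C-2 epimers) | O[C@H]1C/C(C)=C/C(B(O)O)C/C(C)=C/[C@H]2OC(=O)C(CO[Si](c3ccccc3)(c3ccccc3)C(C)(C)C)=C12 | intermediate (not isolated)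
21 | (6R,8S,1(10)E,4E)-13-[tert-butyl(diphenyl)silyl]oxy-8-hydroxy-2-(4,4,5,5-tetramethyl-1,3,2-dioxaborolan-2-yl)germacra-1(10),4,7(11)-trien-12,6-olide (C-2 epimers) | O[C@H]1C/C(C)=C/C(B3OC(C)(C)C(C)(C)O3)C/C(C)=C/[C@H]2OC(=O)C(CO[Si](c3ccccc3)(c3ccccc3)C(C)(C)C)=C12 | intermediate
22 | (6R,8S)-13-[tert-butyl(diphenyl)silyl]oxy-8-(2-methylprop-2-enoyloxy)-2-(4,4,5,5-tetramethyl-1,3,2-dioxaborolan-2-yl)germacra-1(10),4,7(11)-trien-12,6-olide (C-2 epimers) | C=C(C)C(=O)O[C@H]1C/C(C)=C/C(B3OC(C)(C)C(C)(C)O3)C/C(C)=C/[C@H]2OC(=O)C(CO[Si](c3ccccc3)(c3ccccc3)C(C)(C)C)=C12 | intermediate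
23 | (6R,8S)-13-[tert-butyl(diphenyl)silyl]oxy-2-hydroxy-8-(2-methylprop-2-enoyloxy)germacra-1(10),4,7(11)-trien-12,6-olide (C-2 epimers) | C=C(C)C(=O)O[C@H]1C/C(C)=C/C(O)C/C(C)=C/[C@H]2OC(=O)C(CO[Si](c3ccccc3)(c3ccccc3)C(C)(C)C)=C12 | intermediate
24 | (6R,8S)-13-[tert-butyl(diphenyl)silyl]oxy-8-(2-methylprop-2-enoyloxy)-2-oxogermacra-1(10),4,7(11)-trien-12,6-olide | C=C(C)C(=O)O[C@H]1C/C(C)=C/C(=O)C/C(C)=C/[C@H]2OC(=O)C(CO[Si](c3ccccc3)(c3ccccc3)C(C)(C)C)=C12 | intermediate
25 | (2R,6R,8S)-13-[tert-butyl(diphenyl)silyl]oxy-2-hydroxy-8-(2-methylprop-2-enoyloxy)germacra-1(10),4,7(11)-trien-12,6-olide | C=C(C)C(=O)O[C@H]1C/C(C)=C/[C@H](O)C/C(C)=C/[C@H]2OC(=O)C(CO[Si](c3ccccc3)(c3ccccc3)C(C)(C)C)=C12 | intermediate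
26 | (2R,6R,8S)-2,13-dihydroxy-8-(2-methylprop-2-enoyloxy)germacra-1(10),4,7(11)-trien-12,6-olide | C=C(C)C(=O)O[C@H]1C/C(C)=C/[C@H](O)C/C(C)=C/[C@H]2OC(=O)C(CO)=C12 | intermediate
27 | (2R,6R,8S,1(10)E,4E)-2,13-diacetoxy-8-(2-methylprop-2-enoyloxy)germacra-1(10),4,7(11)-trien-12,6-olide (CNP0309304.1) | C=C(C)C(=O)O[C@H]1C/C(C)=C/[C@H](OC(C)=O)C/C(C)=C/[C@H]2OC(=O)C(COC(C)=O)=C12 | target

**Step count**
Total: 17 steps. Longest linear sequence: 16 steps (1 → 27 through steps 1, 2 and 4–17; step 3 is a one-step branch).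

**Three steps most likely to fail, with fallbacks**

Step 5 (carbomagnesiation with a functionalised silylmethyl Grignard reagent; incomplete addition or loss of the silyl ether from the alkenylmagnesium are the risks). The fallback sets out from 5 and comes back at 10. Zinc–ProPhenol alkynylation of 5 with methyl propiolate gives methyl (4R,5E)-4-hydroxy-8,8-dimethoxy-6-methyloct-5-en-2-ynoate F1. Syn-carbocupration with the magnesium cuprate made from the same silylmethyl Grignard reagent and CuI at −78 °C, iodine quench and lactonisation give (5R)-5-[(E)-4,4-dimethoxy-2-methylbut-1-enyl]-3-iodo-4-{[isopropoxy(dimethyl)silyl]methyl}furan-2(5H)-one F2. Stille–Kosugi coupling with Bu3SnCH2OH and Pd(PPh3)4 gives (5R)-5-[(E)-4,4-dimethoxy-2-methylbut-1-enyl]-3-(hydroxymethyl)-4-{[isopropoxy(dimethyl)silyl]methyl}furan-2(5H)-one F3, and silylation with TBDPSCl and imidazole gives 10.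

Step 9 (cross-metathesis of a 1,1-disubstituted alkene; conversion and E/Z ratio are the risks). The fallback sets out from 12 and comes back at 14. (S)-TRIP-catalysed propargylation of 12 with allenylboronic acid pinacol ester gives (5R)-3-{[tert-butyl(diphenyl)silyl]oxymethyl}-5-[(E)-4,4-dimethoxy-2-methylbut-1-enyl]-4-[(1S)-1-hydroxybut-3-ynyl]furan-2(5H)-one F4. Negishi methylalumination (AlMe3, Cp2ZrCl2, H2O, −23 °C, short contact so the lactone survives) and iodinolysis give (5R)-3-{[tert-butyl(diphenyl)silyl]oxymethyl}-5-[(E)-4,4-dimethoxy-2-methylbut-1-enyl]-4-[(1S,3E)-1-hydroxy-4-iodo-3-methylbut-3-enyl]furan-2(5H)-one F5 with the geometry fixed by syn addition. Miyaura borylation (PdCl2(PPh3)2, B2pin2, KOPh, toluene, 50 °C) gives 14.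

Step 11 (the proposed ring contraction; diazoalkane decomposition, oligomerisation and protodeboronation are the risks). The fallback uses known chemistry, sets out from 14 and comes back at 23. Acylation of 14 with methacrylic anhydride, Et3N and DMAP gives the C-8 methacrylate of 14 F6. NaI and chloramine-T in THF/H2O convert the boronate with retention into the corresponding (E)-alkenyl iodide F7. Acetal hydrolysis with 0.1 M HCl in THF gives the iodo aldehyde F8, which is cyclised at once by Nozaki–Hiyama–Kishi reaction (CrCl2, NiCl2 1 mol%, DMSO/THF, 2 mM, 25 °C) to the C-2 epimeric allylic alcohols 23. Steps 14 and 15 then set C-2 as in the main route.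

**Further compounds**

F1 | step 5 | methyl (4R,5E)-4-hydroxy-8,8-dimethoxy-6-methyloct-5-en-2-ynoate | COC(OC)C/C(C)=C/[C@@H](O)C#CC(=O)OC
F2 | step 5 | (5R)-5-[(E)-4,4-dimethoxy-2-methylbut-1-enyl]-3-iodo-4-{[isopropoxy(dimethyl)silyl]methyl}furan-2(5H)-one | COC(OC)C/C(C)=C/[C@H]1OC(=O)C(I)=C1C[Si](C)(C)OC(C)C
F3 | step 5 | (5R)-5-[(E)-4,4-dimethoxy-2-methylbut-1-enyl]-3-(hydroxymethyl)-4-{[isopropoxy(dimethyl)silyl]methyl}furan-2(5H)-one | COC(OC)C/C(C)=C/[C@H]1OC(=O)C(CO)=C1C[Si](C)(C)OC(C)C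
F4 | step 9 | (5R)-3-{[tert-butyl(diphenyl)silyl]oxymethyl}-5-[(E)-4,4-dimethoxy-2-methylbut-1-enyl]-4-[(1S)-1-hydroxybut-3-ynyl]furan-2(5H)-one | COC(OC)C/C(C)=C/[C@H]1OC(=O)C(CO[Si](c2ccccc2)(c2ccccc2)C(C)(C)C)=C1[C@@H](O)CC#C
F5 | step 9 | (5R)-3-{[tert-butyl(diphenyl)silyl]oxymethyl}-5-[(E)-4,4-dimethoxy-2-methylbut-1-enyl]-4-[(1S,3E)-1-hydroxy-4-iodo-3-methylbut-3-enyl]furan-2(5H)-one | COC(OC)C/C(C)=C/[C@H]1OC(=O)C(CO[Si](c2ccccc2)(c2ccccc2)C(C)(C)C)=C1[C@@H](O)C/C(C)=C/I
F6 | step 11 | C-8 methacrylate of 14 | COC(OC)C/C(C)=C/[C@H]1OC(=O)C(CO[Si](c2ccccc2)(c2ccccc2)C(C)(C)C)=C1[C@@H](OC(=O)C(C)=C)C/C(C)=C/B1OC(C)(C)C(C)(C)O1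
F7 | step 11 | (E)-alkenyl iodide from F6 | COC(OC)C/C(C)=C/[C@H]1OC(=O)C(CO[Si](c2ccccc2)(c2ccccc2)C(C)(C)C)=C1[C@@H](OC(=O)C(C)=C)C/C(C)=C/I
F8 | step 11 | iodo aldehyde from F7 | O=CC/C(C)=C/[C@H]1OC(=O)C(CO[Si](c2ccccc2)(c2ccccc2)C(C)(C)C)=C1[C@@H](OC(=O)C(C)=C)C/C(C)=C/I
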